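The numbers in the tables were computed for substances that don't exist; the scatter is artificial.

Ask how isomer of the product stands to target in the flask, early and at the end.

| flask | substrate | free catalyst | remark | time |
|---|---|---|---|---|
| south-west | 0.10 M | 0.86 mM | run made earlier |  |
| north-east | 0.15 M | 0.86 mM | run made earlier |  |
| north-west | 0.20 M | 1.3 mM | run made earlier |  |
| flask | 0.20 M | 0.86 mM |  | 5.0 h |

- south-west (time / h: isomer of the product / %, target / %, substrate / %): 0.500: 14.6, 20.2, 37.7; 0.667: 20.4, 23.4, 26.8; 1.00: 22.8, 24.1, 13.9; 1.50: 29.5, 25.1, 7.9; 2.50: 31.1, 25.0, 1.6; 4.00: 33.4, 26.6, 0; 6.00: 34.6, 24.7, 0.1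
- north-east (time / h: isomer of the product / %, target / %, substrate / %): 0.500: 18.1, 16.9, 37.7; 0.667: 21.7, 20.0, 28.4; 1.00: 23.8, 21.4, 15.3; 1.50: 31.6, 25.5, 7.8; 2.50: 32.7, 23.3, 1.5; 4.00: 31.9, 25.2, 1.5; 6.00: 33.1, 26.2, 0
- north-west (time / h: isomer of the product / %, target / %, substrate / %): 0.500: 18.0, 24.4, 32.9; 1.50: 28.2, 30.0, 5.6; 3.00: 31.1, 30.4, 1.7; 4.00: 31.1, 31.8, 1.4; 6.00: 31.4, 29.6, 0

(each reading ± 1 percentage point)

* ratio of isomer of the product to target at 80 s
* ratio of isomer of the product to target at 5.0 h
* which of isomer of the product and target there is more of at 5.0 h



Build the flask one process at a time. Take the main step first, substrate to target: the ratio of isomer to target stays zero. Add isomer as a second product made in step with target: the ratio becomes one constant. The readings do not show a constant. At 0.500 h the south-west and north-east runs pool to 0.881, and at 4.00 h and 6.00 h to 1.30. So isomer lags, and I put the ratio at 80 s below 0.881, with no closer figure.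

Now work with the fraction left. At 2.50 h the south-west run keeps 1.6% as substrate, less than its 25.0% of target, so late ratios compare nearly finished yields.

Add the catalyst last. The south-west and north-east runs share a catalyst level, differ in substrate, and read 1.33 and 1.26. The north-west run, with more catalyst and also more substrate, reads 1.02, lower than 1.30. Two settings differ there, so laying that fall on the catalyst is my assumption. Define the catalyst slope as the fall in ln(late ratio) per unit rise in ln(catalyst): 0.583. The flask has the catalyst of the pooled runs, so the slope moves nothing. I reckon 1.30, with isomer ahead, taking its larger substrate charge to matter little.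

The forecast gives 0.6 at 80 s, 1.2 at 5.0 h, and isomer of the product ahead: “The flask shares its substrate with one and its catalyst with the others, so its cause is confounded.” My late figure is higher than its figure.

The flask gives 0.109 at 80 s and 1.31 at 5.0 h, with isomer of the product ahead, 32.7% against 25.1%.

    free catalyst + target → spent catalyst B (k = 0.00276 /M/s)
    free catalyst + other conformer → free catalyst + isomer of the product (k = 3.57 /M/s)
    substrate ⇌ other conformer (K = 0.598, k = 2.15 × 10⁻⁴ /s)
    2 free catalyst → spent catalyst A (k = 0.235 /M/s)
    substrate + free catalyst → free catalyst + target (k = 0.259 /M/s)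
    substrate → uncatalysed product (k = 2.03 × 10⁻⁴ /s)

The forecast and the flask part at 80 s, where the flask stands below 0.6. In the flask, hold the substrate's half-life by uncatalysed product alone, 0.95 h, against its half-life by the target step at 5.00 h, 36 h, which is longer. The flask then has 2.42% of its free catalyst and holds 41.4% as uncatalysed product. Take the slope of 0.583 to a second flask, the same but with 0.0022 M of free catalyst: it gives 0.749. That second flask gives 0.725, with 38.3% of target against 27.8% of isomer of the product.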